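The route builds ring B of the apigenin half last. That ring is a 1,4-disubstituted benzene: C1' is bonded to chromone C2, C4' bears the diaryl ether oxygen, and C2', C3', C5' and C6' carry hydrogen. It is therefore cut into the C3–C6 diene of a 4-aryloxy-2-pyrone and the two carbons of a terminal alkyne. One thermal Diels–Alder/retro-Diels–Alder operation should form C2'–C3' and C1'–C6', expel carbon dioxide, close the benzene ring and join both flavone halves. The precursors are the 2-pyron-4-yl ether of 5,7-di-O-benzyl-6-hydroxy-4'-methoxyflavone and 5,7-bis(benzyloxy)-2-ethynylchromone, both made from one dibenzylated phloracetophenone; only debenzylation follows.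

Key step: step 12

Remark: the bridged lactone adduct of the key step is racemic and loses both bridgehead stereocentres on aromatisation; the target has no stereocentre, so no step needs stereocontrol.

Step 1
Reactants: 1 2',4',6'-trihydroxyacetophenone
Product: 2 1-[2,4-bis(benzyloxy)-6-hydroxyphenyl]ethanone
Conditions: BnBr (2.1 equiv), K2CO3, DMF, rt
Reagents that add atoms: benzyl bromide, BrCc1ccccc1
Why: Williamson ether synthesis in which the 4-OH and one ortho OH are alkylated, while the remaining ortho OH is hydrogen-bonded to the acetyl carbonyl, is the least nucleophilic and should stay free.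

Step 2
Reactants: 2 1-[2,4-bis(benzyloxy)-6-hydroxyphenyl]ethanone
Product: 4 1-[2,4-bis(benzyloxy)-3,6-dihydroxyphenyl]ethanone, via potassium aryl sulfate 3 (not isolated)
Conditions: K2S2O8, aq. NaOH, pyridine, 15 °C to rt; then aq. HCl, Na2SO3, 80 °C
Reagents that add atoms: potassium peroxodisulfate, [K+].[K+].[O-]S(=O)(=O)OOS(=O)(=O)[O-]
Why: Elbs persulfate oxidation, in which the phenoxide attacks a peroxide oxygen through the carbon para to the free hydroxyl and the aryl sulfate so formed is hydrolysed by warm dilute acid that should leave the benzyl ethers intact.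

Step 3
Reactants: 4 1-[2,4-bis(benzyloxy)-3,6-dihydroxyphenyl]ethanone; 5 4-methoxybenzoyl chloride
Product: 6 1-[2,4-bis(benzyloxy)-3,6-dihydroxyphenyl]-3-(4-methoxyphenyl)propane-1,3-dione
Conditions: LiN(SiMe3)2 (4 equiv), THF, −78 to −10 °C; 5 (1 equiv), −78 °C to rt; aq. HCl
Reagents that add atoms: none
Why: Claisen-type C-acylation of the trilithium species (two phenoxides and the ketone enolate), in which the enolate carbon is the most nucleophilic site because one phenoxide is chelated and the other is flanked by two benzyloxy groups, and the fourth equivalent of base deprotonates the β-diketone so that it is not acylated again.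

Step 4
Reactants: 6 1-[2,4-bis(benzyloxy)-3,6-dihydroxyphenyl]-3-(4-methoxyphenyl)propane-1,3-dione
Product: 7 5,7-bis(benzyloxy)-6-hydroxy-2-(4-methoxyphenyl)-4H-chromen-4-one
Conditions: NaOAc, AcOH, 100 °C
Reagents that add atoms: none
Why: Cyclodehydration of an o-hydroxyaryl 1,3-diketone (the ring-closing stage of the Baker–Venkataraman flavone synthesis), in which only the hydroxyl ortho to the ketone can close the pyranone, the other hydroxyl becomes the free 6-OH, and the buffered medium should spare the benzyl ethers.

Step 5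
Reactants: 8 ethyl acetoacetate; 9 ethyl formate
Product: 11 4-hydroxy-2H-pyran-2-one, via ethyl 3,5-dioxopentanoate 10 (not isolated)
Conditions: NaH then n-BuLi, THF, 0 °C; 9, −78 to 0 °C; then 6 M HCl, rt
Reagents that add atoms: none
Why: Claisen acylation of the acetoacetate dianion at its terminal carbon by the formate ester gives the 3,5-dioxo ester, whose chelated enol oxygen at C5 should lactonise onto the ethyl ester under acid to give the 4-hydroxy-2-pyrone.

Step 6
Reactants: 11 4-hydroxy-2H-pyran-2-one
Product: 12 4-bromo-2H-pyran-2-one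
Conditions: Bu4NBr, P2O5, toluene, 100 °C
Reagents that add atoms: tetrabutylammonium bromide, CCCC[N+](CCCC)(CCCC)CCCC.[Br-]
Why: Bromodehydroxylation of a vinylogous acid, in which phosphorylation turns the 4-OH into a leaving group that bromide displaces at C4 by addition–elimination, as is established for 4-hydroxy-6-methyl-2-pyrone and 4-hydroxycoumarins.

Step 7
Reactants: 7 5,7-bis(benzyloxy)-6-hydroxy-2-(4-methoxyphenyl)-4H-chromen-4-one; 12 4-bromo-2H-pyran-2-one
Product: 13 4-{[5,7-bis(benzyloxy)-2-(4-methoxyphenyl)-4-oxo-4H-chromen-6-yl]oxy}-2H-pyran-2-one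
Conditions: Cs2CO3, MeCN, rt to 40 °C
Reagents that add atoms: none
Why: Conjugate addition–elimination (vinylogous acyl substitution) of the cesium 6-phenoxide at pyrone C4, with bromide chosen over a sulfonate leaving group so that the hindered phenoxide has no sulfur centre to attack, and with the 6-OH as the only free hydroxyl of 7.

Step 8
Reactants: 2 1-[2,4-bis(benzyloxy)-6-hydroxyphenyl]ethanone; 14 diethyl oxalate
Product: 16 ethyl 5,7-bis(benzyloxy)-4-oxo-4H-chromene-2-carboxylate, via aryl dioxobutanoate 15 (not isolated)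
Conditions: NaOEt, EtOH/THF, 60 °C; then conc. HCl, 60 °C
Reagents that add atoms: none
Why: Crossed Claisen condensation of the methyl ketone with non-enolisable diethyl oxalate followed by acid-catalysed cyclodehydration through the free ortho hydroxyl, the standard entry to chromone-2-carboxylates.

Step 9
Reactants: 16 ethyl 5,7-bis(benzyloxy)-4-oxo-4H-chromene-2-carboxylate
Product: 17 5,7-bis(benzyloxy)-2-(hydroxymethyl)-4H-chromen-4-one
Conditions: NaBH4, MeOH/THF, 0 °C
Reagents that add atoms: none
Why: Chemoselective borohydride reduction of the ester, which is activated by the electron-poor C2 of the pyranone, while the C4 carbonyl is a vinylogous ester that should resist NaBH4 at this temperature.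

Step 10
Reactants: 17 5,7-bis(benzyloxy)-2-(hydroxymethyl)-4H-chromen-4-one
Product: 18 5,7-bis(benzyloxy)-4-oxo-4H-chromene-2-carbaldehyde
Conditions: Dess–Martin periodinane, CH2Cl2, 0 °C to rt
Reagents that add atoms: none
Why: Dess–Martin oxidation of the primary allylic-type alcohol should stop at the non-enolisable aldehyde under neutral anhydrous conditions.

Step 11
Reactants: 18 5,7-bis(benzyloxy)-4-oxo-4H-chromene-2-carbaldehyde
Product: 19 5,7-bis(benzyloxy)-2-ethynyl-4H-chromen-4-one
Conditions: dimethyl (1-diazo-2-oxopropyl)phosphonate, K2CO3, MeOH/THF, 0 °C to rt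
Reagents that add atoms: dimethyl (1-diazo-2-oxopropyl)phosphonate, COP(=O)(OC)C(=[N+]=[N-])C(C)=O
Why: Ohira–Bestmann variant of the Seyferth–Gilbert homologation, in which methanolysis of the reagent frees the diazomethylphosphonate anion, this olefinates the non-enolisable aldehyde, and loss of N2 with a 1,2-hydrogen shift gives the terminal alkyne, low temperature and short contact time limiting base-mediated addition of methanol to the product.

Step 12
Reactants: 13 4-{[5,7-bis(benzyloxy)-2-(4-methoxyphenyl)-4-oxo-4H-chromen-6-yl]oxy}-2H-pyran-2-one; 19 5,7-bis(benzyloxy)-2-ethynyl-4H-chromen-4-one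
Product: 21 5,7,5'',7''-tetra-O-benzylcryptomerin A, via bridged lactone adduct 20 (not isolated)
Conditions: 19 (1.5 equiv), BHT (cat.), 1,2-dichlorobenzene, 160 °C, sealed tube
Reagents that add atoms: none
Why: The pyrone of 13 acts as the diene through C3=C4–C5=C6 and adds to the alkyne of 19 in a normal-demand Diels–Alder reaction, giving the 2-oxabicyclo[2.2.2]octadienone 20, which loses CO2 by retro-Diels–Alder reaction at the same temperature. The closest known reaction type is the benzannulation of 2-pyrones, 4-alkoxy-2-pyrones included, with electron-poor alkynes by cycloaddition and decarboxylation. The new six-membered carbocycle (ring B of the apigenin half) is closed by an intermolecular [4+2] cycloaddition that forms both σ bonds, C3'–C2' from pyrone C3 to the terminal alkyne carbon and C6'–C1' from pyrone C6 to the chromone-bearing carbon, and it becomes aromatic when the O–C(=O) bridge leaves. No stereocentre is created in the product, since the two bridgehead centres of racemic 20 are erased on aromatisation. The step needs para orientation and chemoselectivity for the alkyne: the 4-aryloxy group and the ring oxygen both make C3 the nucleophilic diene terminus, and conjugation through chromone C2=C3 to the C4 carbonyl makes the terminal alkyne carbon the electrophilic one, so their union sets the ether oxygen para to the chromone. The trisubstituted C2=C3 bonds of the two pyranones are far poorer dienophiles than the unhindered terminal alkyne, and irreversible loss of CO2 drives the sequence forward.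

Step 13
Reactants: 21 5,7,5'',7''-tetra-O-benzylcryptomerin A
Product: 22 cryptomerin A
Conditions: BCl3, C6HMe5, CH2Cl2, −78 to −40 °C; then MeOH
Reagents that add atoms: none
Why: Lewis acid debenzylation in which BCl3 ionises the four aryl benzyl ethers and pentamethylbenzene traps the benzyl cations by Friedel–Crafts alkylation, while the non-chelated aryl methyl ether, the diaryl ether and both pyranones should be untouched at low temperature.

Compound list
1 | 2',4',6'-trihydroxyacetophenone | CC(=O)c1c(O)cc(O)cc1O | starting material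
2 | 1-[2,4-bis(benzyloxy)-6-hydroxyphenyl]ethanone | CC(=O)c1c(O)cc(OCc2ccccc2)cc1OCc1ccccc1 | intermediate
3 | potassium 3-acetyl-2,6-bis(benzyloxy)-4-hydroxyphenyl sulfate (not isolated) | CC(=O)c1c(O)cc(OCc2ccccc2)c(OS(=O)(=O)[O-])c1OCc1ccccc1.[K+] | intermediate
4 | 1-[2,4-bis(benzyloxy)-3,6-dihydroxyphenyl]ethanone | CC(=O)c1c(O)cc(OCc2ccccc2)c(O)c1OCc1ccccc1 | intermediate
5 | 4-methoxybenzoyl chloride | COc1ccc(C(=O)Cl)cc1 | starting material
6 | 1-[2,4-bis(benzyloxy)-3,6-dihydroxyphenyl]-3-(4-methoxyphenyl)propane-1,3-dione | COc1ccc(C(=O)CC(=O)c2c(O)cc(OCc3ccccc3)c(O)c2OCc2ccccc2)cc1 | intermediate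
7 | 5,7-bis(benzyloxy)-6-hydroxy-2-(4-methoxyphenyl)-4H-chromen-4-one | COc1ccc(-c2cc(=O)c3c(OCc4ccccc4)c(O)c(OCc4ccccc4)cc3o2)cc1 | intermediate
8 | ethyl acetoacetate | CCOC(=O)CC(C)=O | starting material
9 | ethyl formate | CCOC=O | starting material
10 | ethyl 3,5-dioxopentanoate (not isolated; reacts as its 5-hydroxy-4-ene enol) | CCOC(=O)CC(=O)CC=O | intermediate
11 | 4-hydroxy-2H-pyran-2-one | O=c1cc(O)cco1 | intermediate
12 | 4-bromo-2H-pyran-2-one | O=c1cc(Br)cco1 | intermediate
13 | 4-{[5,7-bis(benzyloxy)-2-(4-methoxyphenyl)-4-oxo-4H-chromen-6-yl]oxy}-2H-pyran-2-one | O=c1cc(Oc2c(OCc3ccccc3)cc3oc(-c4ccc(OC)cc4)cc(=O)c3c2OCc2ccccc2)cco1 | intermediate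
14 | diethyl oxalate | CCOC(=O)C(=O)OCC | starting material
15 | ethyl 4-[2,4-bis(benzyloxy)-6-hydroxyphenyl]-2,4-dioxobutanoate (not isolated) | CCOC(=O)C(=O)CC(=O)c1c(O)cc(OCc2ccccc2)cc1OCc1ccccc1 | intermediate
16 | ethyl 5,7-bis(benzyloxy)-4-oxo-4H-chromene-2-carboxylate | CCOC(=O)c1cc(=O)c2c(OCc3ccccc3)cc(OCc3ccccc3)cc2o1 | intermediate
17 | 5,7-bis(benzyloxy)-2-(hydroxymethyl)-4H-chromen-4-one | OCc1cc(=O)c2c(OCc3ccccc3)cc(OCc3ccccc3)cc2o1 | intermediate
18 | 5,7-bis(benzyloxy)-4-oxo-4H-chromene-2-carbaldehyde | O=Cc1cc(=O)c2c(OCc3ccccc3)cc(OCc3ccccc3)cc2o1 | intermediate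
19 | 5,7-bis(benzyloxy)-2-ethynyl-4H-chromen-4-one | C#Cc1cc(=O)c2c(OCc3ccccc3)cc(OCc3ccccc3)cc2o1 | intermediate
20 | racemic 5-{[5,7-bis(benzyloxy)-2-(4-methoxyphenyl)-4-oxo-4H-chromen-6-yl]oxy}-7-[5,7-bis(benzyloxy)-4-oxo-4H-chromen-2-yl]-2-oxabicyclo[2.2.2]octa-5,7-dien-3-one (not isolated; one enantiomer drawn, bridgehead configurations tied by the bicycle) | O=C1O[C@H]2C=C(Oc3c(OCc4ccccc4)cc4oc(-c5ccc(OC)cc5)cc(=O)c4c3OCc3ccccc3)[C@@H]1C=C2c1cc(=O)c2c(OCc3ccccc3)cc(OCc3ccccc3)cc2o1 | intermediate
21 | 5,7,5'',7''-tetra-O-benzylcryptomerin A, 5,7-bis(benzyloxy)-6-{4-[5,7-bis(benzyloxy)-4-oxo-4H-chromen-2-yl]phenoxy}-2-(4-methoxyphenyl)-4H-chromen-4-one | COc1ccc(-c2cc(=O)c3c(OCc4ccccc4)c(Oc4ccc(-c5cc(=O)c6c(OCc7ccccc7)cc(OCc7ccccc7)cc6o5)cc4)c(OCc4ccccc4)cc3o2)cc1 | intermediate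
22 | cryptomerin A, 6-[4-(5,7-dihydroxy-4-oxo-4H-chromen-2-yl)phenoxy]-5,7-dihydroxy-2-(4-methoxyphenyl)-4H-chromen-4-one | COc1ccc(-c2cc(=O)c3c(O)c(Oc4ccc(-c5cc(=O)c6c(O)cc(O)cc6o5)cc4)c(O)cc3o2)cc1 | target

Total step count: 13 steps.
Longest linear sequence: 7 steps (steps 1, 2, 3, 4, 7, 12, 13; the alkyne branch through steps 1, 8, 9, 10, 11, 12, 13 is equally long).

Steps most likely to fail

Step 12. The terminal alkyne may oligomerise at the temperature the cycloaddition needs, or the addition may proceed with mixed orientation so that a meta-linked ring forms alongside the para one. The fallback joins the halves through the ether bond first and builds the second flavone afterwards; it sets out from 7 and comes back to the route at 21. Nucleophilic aromatic substitution of 4-fluorobenzaldehyde by the phenoxide of 7 (K2CO3, DMF, 100 °C) should give 4-{[5,7-bis(benzyloxy)-2-(4-methoxyphenyl)-4-oxo-4H-chromen-6-yl]oxy}benzaldehyde F1. Claisen–Schmidt condensation of this aldehyde with acetophenone 2 (KOH, EtOH/THF, rt) should give the 2'-hydroxychalcone (E)-1-[2,4-bis(benzyloxy)-6-hydroxyphenyl]-3-(4-{[5,7-bis(benzyloxy)-2-(4-methoxyphenyl)-4-oxo-4H-chromen-6-yl]oxy}phenyl)prop-2-en-1-one F2. Oxidative cyclisation of the chalcone with catalytic I2 in DMSO at 120 °C should then close the second pyranone and deliver 21.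

Step 11. Methoxide may add to the newly formed conjugated alkyne or open the pyranone at C2 before the homologation is complete. The fallback makes the alkyne by olefination and elimination in aprotic media; it sets out from 18 and comes back at 19. Wittig reaction of 18 with bromomethylenetriphenylphosphorane (from Ph3PCH2Br bromide and KOtBu, THF, −78 °C) should give (Z)-5,7-bis(benzyloxy)-2-(2-bromoethenyl)-4H-chromen-4-one F3. Anti elimination of hydrogen bromide with DBU in MeCN at 50 °C should give 19 with no nucleophilic solvent present.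

Step 2. The oxidation may stall because the phenoxide of the dibenzyl ether is poorly soluble in the aqueous base and the para carbon is shielded by two benzyloxy groups, and the hydroquinone may be oxidised further during hydrolysis. The fallback passes through the quinone oxidation level; it sets out from 2 and comes back at 4. Teuber oxidation of 2 with potassium nitrosodisulfonate (KSO3)2NO in KH2PO4-buffered aqueous acetone should give the para-quinone 2-acetyl-3,5-bis(benzyloxy)cyclohexa-2,5-diene-1,4-dione F4. Reduction of the quinone with Na2S2O4 in EtOAc/water should give hydroquinone 4.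

Further compounds
F1 | step 12 | 4-{[5,7-bis(benzyloxy)-2-(4-methoxyphenyl)-4-oxo-4H-chromen-6-yl]oxy}benzaldehyde | O=Cc1ccc(Oc2c(OCc3ccccc3)cc3oc(-c4ccc(OC)cc4)cc(=O)c3c2OCc2ccccc2)cc1
F2 | step 12 | (E)-1-[2,4-bis(benzyloxy)-6-hydroxyphenyl]-3-(4-{[5,7-bis(benzyloxy)-2-(4-methoxyphenyl)-4-oxo-4H-chromen-6-yl]oxy}phenyl)prop-2-en-1-one | O=C(/C=C/c1ccc(Oc2c(OCc3ccccc3)cc3oc(-c4ccc(OC)cc4)cc(=O)c3c2OCc2ccccc2)cc1)c1c(O)cc(OCc2ccccc2)cc1OCc1ccccc1
F3 | step 11 | (Z)-5,7-bis(benzyloxy)-2-(2-bromoethenyl)-4H-chromen-4-one | Br/C=C\c1cc(=O)c2c(OCc3ccccc3)cc(OCc3ccccc3)cc2o1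
F4 | step 2 | 2-acetyl-3,5-bis(benzyloxy)cyclohexa-2,5-diene-1,4-dione | CC(=O)C1=C(OCc2ccccc2)C(=O)C(OCc2ccccc2)=CC1=O
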